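# Proposed synthesis of the target gibberellin (number 66 of the gibberellin A series)

**Plan**

- Retrosynthesis: take off the C17 methylene and reduce-level the C15 carbinol to a 17-nor 15-ketone, then cut C13–C16 together with an auxiliary C12–C16 bond. This works because ring D is the five-membered ring C8–C14–C13–C16–C15 spanning C8 and C13 of ring C, with its oxygen-bearing C15 on quaternary C8 and C16 on C13, so a C8 diazomethyl ketone (C15, C16) can hand C16 as a carbene to a C12=C13 alkene.
- Earlier cuts: ring A at C4–C5 (aldol condensation) and C10–C1 (Michael addition), C4–C18 (enolate methylation), C6–C7 (dianion alkylation); ring B at C9–C10 (intramolecular Michael addition) and C8–C6 (alkylation of a benzoate-derived dienolate).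
- Forward order: ring C (from tert-butyl benzoate), ring B, ring A, and ring D last. Ring C is in place before C10 becomes quaternary, so the C1 chain enters anti to ring C and the C20 ester ends up syn to it.
- Stereochemistry: C8 and C9 from an organocatalytic desymmetrisation of a cyclohexadienone; C10 from convex-face Michael addition; C5 and C4 from hydride and MeI entering anti to the axial C20 ester.
- C6 is fixed by a cis C7/C15 anhydride, C13 by the tether in the carbene addition, and C15 by exo-face hydride delivery.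

Key step: step 17

Assumptions:
- α is the face of C19/C20 and β the face of H5, H9, C7 and C15 (gibberellane numbering throughout).
- The quinine-derived catalyst of step 4 is taken to give the enantiomer drawn for 7; otherwise its quinidine-derived pseudo-enantiomer is used.
- Labile or transient centres (C10 in 7–14, C12 in 9–11, C6 in 14–24) are drawn as the expected epimer, and both epimers converge.
- 4-Methoxybenzyl chloromethyl ether is moisture-sensitive and is taken to be used freshly prepared.

**Route**

Step 1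
Reactants: 1 tert-butyl benzoate; 2 methyl (E)-4-bromo-3-methoxybut-2-enoate
Product: 4 tert-butyl 1-[(E)-2,4-dimethoxy-4-oxobut-2-enyl]cyclohexa-2,5-diene-1-carboxylate, via lithium dienolate 3 (not isolated)
Conditions: Li (2.0 equiv), NH3(l)/THF, t-BuOH (1 equiv), −78 °C; then 2, −78 °C → rt
Reagents that add atoms: none
Why: Birch reductive alkylation: reduction and para protonation of the benzoate give dienolate 3, which the allylic bromide alkylates at the ipso carbon to create quaternary C8 (the diene is still symmetric, so no stereocentre arises).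

Step 2
Reactants: 4 tert-butyl 1-[(E)-2,4-dimethoxy-4-oxobut-2-enyl]cyclohexa-2,5-diene-1-carboxylate
Product: 5 tert-butyl 1-[(E)-2,4-dimethoxy-4-oxobut-2-enyl]-4-oxocyclohexa-2,5-diene-1-carboxylate
Conditions: (C5H5NH)2Cr2O7, t-BuOOH, Celite, PhH, rt
Reagents that add atoms: tert-butyl hydroperoxide, CC(C)(C)OO
Why: Allylic oxidation by (C5H5NH)2Cr2O7/t-BuOOH attacks the doubly allylic C12 methylene and should give the cross-conjugated 4,4-disubstituted cyclohexadienone, the electron-poor β-methoxy enoate being inert.

Step 3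
Reactants: 5 tert-butyl 1-[(E)-2,4-dimethoxy-4-oxobut-2-enyl]-4-oxocyclohexa-2,5-diene-1-carboxylate
Product: 6 tert-butyl 1-(4-methoxy-2,4-dioxobutyl)-4-oxocyclohexa-2,5-diene-1-carboxylate
Conditions: 1 M HCl, THF, 0 °C → rt
Reagents that add atoms: water, O
Why: Acid hydrolysis of the enol ether (a vinylogous carbonate) unmasks the C20–C10–C5 β-keto ester at an acidity the tert-butyl ester tolerates.

Step 4
Reactants: 6 tert-butyl 1-(4-methoxy-2,4-dioxobutyl)-4-oxocyclohexa-2,5-diene-1-carboxylate
Product: 7 cis-fused BC enone (C5 and C12 ketones; C13=C14; C10 CO2Me; C8 CO2t-Bu β and cis to H9)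
Conditions: quinine-derived 9-amino-9-deoxy-epi thiourea bearing a 3,5-bis(trifluoromethyl)phenyl group (10 mol %), PhMe, −20 °C
Reagents that add atoms: none
Why: Desymmetrising intramolecular Michael addition (5-exo-trig) of C10 onto C9 under bifunctional amine–thiourea catalysis; the tether enforces the cis B/C fusion and the catalyst selects one of the two enantiotopic enone arms, which sets C8 and C9.

Step 5
Reactants: 7 cis-fused BC enone
Product: 9 C12 allylic alcohol of the BC system (C13=C14 retained), via lithium enolate 8 (not isolated)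
Conditions: LiN(SiMe3)2 (1.05 equiv), THF, −78 °C; i-Bu2AlH (1.2 equiv), −78 °C; aq. KNaC4H4O6
Reagents that add atoms: none
Why: Chemoselective 1,2-reduction: the β-keto ester is masked in situ as its lithium enolate, so i-Bu2AlH should add only to the ring C enone carbonyl; the C12 configuration is irrelevant because C12 becomes sp2 in step 6.

Step 6
Reactants: 9 C12 allylic alcohol of the BC system
Product: 12 cis-fused BC β-keto ester with C12=C13 (C5 ketone; C10 CO2Me; C8 CO2t-Bu), via allylic sulfonylhydrazine 10 (not isolated), via allylic diazene 11 (not isolated)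
Conditions: PPh3, EtO2CN=NCO2Et, 2-O2NC6H4SO2NHNH2, N-methylmorpholine, −30 °C → rt
Reagents that add atoms: none
Why: Mitsunobu displacement by the sulfonylhydrazide, loss of sulfinic acid and retro-ene loss of N2 from the allylic diazene deliver hydrogen to C14 and move the alkene to C12=C13 (reductive 1,3-transposition of an allylic alcohol).

Step 7
Reactants: 12 cis-fused BC β-keto ester with C12=C13
Product: 14 C6-[(4-methoxybenzyloxy)methyl] BC β-keto ester (6β), via dilithium dianion 13 (not isolated)
Conditions: LiN(i-Pr)2 (2.2 equiv), THF, −78 → 0 °C; 4-MeOC6H4CH2OCH2Cl, −78 °C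
Reagents that add atoms: 4-methoxybenzyl chloromethyl ether, COc1ccc(COCCl)cc1
Why: γ-Alkylation of a β-keto ester dianion: the second deprotonation can occur only at C6, the more reactive carbanion, which takes up the masked C7 carbon, expected on the convex face (6β); a 6α epimer would be corrected in step 14.

Step 8
Reactants: 14 C6-[(4-methoxybenzyloxy)methyl] BC β-keto ester; 15 methyl 5-methoxy-3-oxopentanoate
Product: 17 C10 Michael adduct (C10 quaternary; CO2Me α; 5-methoxy-3,5-dioxopentyl chain β), via methyl 3-oxopent-4-enoate 16 (not isolated)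
Conditions: Cs2CO3 (0.2 equiv), MeCN, 0 °C → rt
Reagents that add atoms: none
Why: Michael addition of the C10 β-keto ester to vinyl ketone 16, released from 15 by β-elimination of methanol (first half of a Robinson annulation); the acceptor should approach the convex face anti to C11, so C1 enters β and the C20 ester stays α, syn to ring C.

Step 9
Reactants: 17 C10 Michael adduct
Product: 18 ABC tricyclic enone (ring A 3-oxo with C4=C5 and C19 CO2Me on C4)
Conditions: piperidine (0.2 equiv), AcOH (0.2 equiv), PhMe, 4 Å MS, 60 °C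
Reagents that add atoms: none
Why: Intramolecular Knoevenagel-type aldol condensation of the C4 methylene onto the C5 ketone closes the six-membered ring A and dehydrates to the alkylidene β-keto ester.

Step 10
Reactants: 18 ABC tricyclic enone
Product: 20 3-oxo-4β-methyl-5β-H tricycle (C19 CO2Me α; trans A/B fusion), via lithium enolate 19 (not isolated)
Conditions: LiBH(s-Bu)3, THF, −78 °C; then MeI, DMPU, −78 °C → rt
Reagents that add atoms: iodomethane, CI
Why: Tandem conjugate reduction–alkylation: LiBH(s-Bu)3 adds hydride to the doubly activated C5 from the β face, anti to the axial C20 ester (H5 trans to C20), and enolate 19 is C-methylated on the same face, leaving the C19 ester axial and cis to C20.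

Step 11
Reactants: 20 3-oxo-4β-methyl-5β-H tricycle
Product: 22 3-deoxy tricycle (C19 and C20 methyl esters; C15 tert-butyl ester; C7 PMB ether; C12=C13), via tosylhydrazone 21 (not isolated)
Conditions: TsNHNH2, AcOH (cat.), EtOH, 78 °C; then catecholborane, CHCl3, 0 °C → rt; NaOAc·3H2O, 60 °C
Reagents that add atoms: none
Why: Caglioti-type deoxygenation: hydride reduction of the tosylhydrazone and loss of sulfinate and N2 remove the C3 carbonyl under conditions that spare esters and the isolated alkene.

Step 12
Reactants: 22 3-deoxy tricycle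
Product: 23 C7 primary alcohol
Conditions: DDQ, CH2Cl2/pH 7 buffer (10:1), 0 °C → rt
Reagents that add atoms: none
Why: Oxidative cleavage of the 4-methoxybenzyl ether (benzylic hydride abstraction, hydrolysis of the oxocarbenium ion) frees the alcohol without touching the alkene or esters.

Step 13
Reactants: 23 C7 primary alcohol
Product: 24 C7 carboxylic acid
Conditions: TEMPO (0.2 equiv), PhI(OAc)2 (2.2 equiv), MeCN/H2O (1:1), rt
Reagents that add atoms: water, O
Why: Nitroxyl-catalysed oxidation (oxoammonium cycle) takes the primary alcohol through the aldehyde hydrate to the acid and is inert towards C12=C13.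

Step 14
Reactants: 24 C7 carboxylic acid
Product: 26 C7/C15 cyclic anhydride (6β), via diacid 25 (not isolated)
Conditions: CF3CO2H/CH2Cl2 (1:3), 0 °C; evaporate; Ac2O, NaOAc (0.2 equiv), 100 °C
Reagents that add atoms: none
Why: Acidolysis of the tert-butyl ester and dehydration give the five-membered anhydride, which can form only with C7 and C15 cis; a 6α acid epimerises through its enolisable mixed anhydride, so C6 is fixed as 6β.

Step 15
Reactants: 26 C7/C15 cyclic anhydride
Product: 27 C15 acid with C7, C19 and C20 methyl esters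
Conditions: MeOH, DMAP (0.1 equiv), CH2Cl2, rt; aq. HCl work-up
Reagents that add atoms: methanol, CO
Why: Regioselective methanolysis of the unsymmetrical anhydride should occur at the less hindered C7 carbonyl (on a CH) and not at the neopentyl C15 carbonyl on quaternary C8, and the mild base does not epimerise C6.

Step 16
Reactants: 27 C15 acid with C7, C19 and C20 methyl esters
Product: 29 C8 diazomethyl ketone with C12=C13 (C7, C19 and C20 methyl esters), via acid chloride 28 (not isolated)
Conditions: (COCl)2, DMF (cat.), CH2Cl2, 0 °C → rt; evaporate; Me3SiCHN2 (3 equiv), MeCN/THF (1:1), 0 °C → rt; aqueous work-up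
Reagents that add atoms: (trimethylsilyl)diazomethane, C[Si](C)(C)C=[N+]=[N-]
Why: Arndt–Eistert-type diazoketone synthesis: the acid chloride C-acylates the silyl diazomethane, a second equivalent of which takes up the HCl, and the silyl group is lost on work-up; C8 is quaternary, so no ketene can form.

Step 17
Reactants: 29 C8 diazomethyl ketone with C12=C13
Product: 30 12,16-cyclo 15-ketone (cyclopropyl ketone) trimethyl ester
Conditions: Rh2(OAc)4 (1 mol %), CH2Cl2, rt, slow addition of 29
Reagents that add atoms: none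
Why: Rh2(OAc)4 decomposes the diazoketone with loss of N2 to an electrophilic rhodium-bound carbenoid at C16, which adds in one asynchronous step across C12=C13 (intramolecular carbenoid cyclopropanation). The closest known reaction type is the closure of γ,δ-unsaturated α-diazoketones to bicyclo[3.1.0]hexan-2-ones, here on a cyclohex-3-enyl diazomethyl ketone. Ring D (C8, C15, C16, C13, C14) closes by bonding C16 to the proximal alkene carbon C13 in a five-membered exo mode, and the three-membered ring closes by bonding C16 to C12. C13, C12 and C16 are all set by the tether: the acyl arm stands on the β face of ring C at C8, the carbenoid can reach the alkene only from that face, and the cyclopropane is necessarily cis-fused. The step needs cyclopropanation to win over C–H insertion (C5–H, C11–H) and over attack on the ester carbonyls; the γ,δ position of the only alkene, the preference of Rh2(OAc)4 carbenoids for π bonds and slow addition secure this.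

Step 18
Reactants: 30 12,16-cyclo 15-ketone trimethyl ester
Product: 31 17-nor 15-ketone trimethyl ester (bicyclo[3.2.1]octanone CD system; C16 as CH2)
Conditions: SmI2 (2.5 equiv), THF/MeOH (10:1), −78 °C
Reagents that add atoms: none
Why: Reductive cyclopropyl ketone cleavage: the ketyl opens the bond that overlaps best with the carbonyl π system, C12–C16 (exocyclic to the cyclopentanone), not C13–C16, and the C12 carbanion and the enolate are protonated by methanol.

Step 19
Reactants: 31 17-nor 15-ketone trimethyl ester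
Product: 32 16-methylene 15-ketone trimethyl ester
Conditions: (CH2O)n, i-Pr2NH2+ CF3CO2− (1 equiv), CF3CO2H (0.1 equiv), THF, 65 °C
Reagents that add atoms: formaldehyde (as paraformaldehyde), C=O
Why: Mannich-type α-methylenation: the ketone can enolise only towards C16 because C8 is quaternary, and the aminomethyl adduct eliminates to the exocyclic enone.

Step 20
Reactants: 32 16-methylene 15-ketone trimethyl ester
Product: 33 trimethyl ester of the target gibberellin (15β-alcohol)
Conditions: NaBH4, CeCl3·7H2O, MeOH, −78 → 0 °C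
Reagents that add atoms: none
Why: Luche 1,2-reduction: hydride should reach C15 from the exo face of the bicyclo[3.2.1]octenone, away from the C9–C11–C12 bridge and its axial C11 hydrogen, giving the endo (15β) alcohol.

Step 21
Reactants: 33 trimethyl ester of the target gibberellin
Product: 34 the target gibberellin (15β-hydroxy 7,19,20-triacid)
Conditions: NaSEt (10 equiv), DMF, 90 °C; then aq. HCl
Reagents that add atoms: none
Why: Nucleophilic demethylation of methyl esters: the thiolate attacks the methyl carbons (alkyl–oxygen cleavage), which frees the hindered C19 and C20 acids and the C7 acid alike, without acyl substitution and without harming the allylic alcohol.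

**Compound list**

1 | tert-butyl benzoate | CC(C)(C)OC(=O)c1ccccc1 | starting material
2 | methyl (E)-4-bromo-3-methoxybut-2-enoate | COC(=O)/C=C(/OC)CBr | starting material
3 | lithium dienolate of tert-butyl cyclohexa-2,5-diene-1-carboxylate | [Li+].[O-]C(OC(C)(C)C)=C1C=CCC=C1 | intermediate
4 | tert-butyl 1-[(E)-2,4-dimethoxy-4-oxobut-2-enyl]cyclohexa-2,5-diene-1-carboxylate | COC(=O)/C=C(/OC)CC1(C=CCC=C1)C(=O)OC(C)(C)C | intermediate
5 | tert-butyl 1-[(E)-2,4-dimethoxy-4-oxobut-2-enyl]-4-oxocyclohexa-2,5-diene-1-carboxylate | COC(=O)/C=C(/OC)CC1(C=CC(=O)C=C1)C(=O)OC(C)(C)C | intermediate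
6 | tert-butyl 1-(4-methoxy-2,4-dioxobutyl)-4-oxocyclohexa-2,5-diene-1-carboxylate | COC(=O)CC(=O)CC1(C=CC(=O)C=C1)C(=O)OC(C)(C)C | intermediate
7 | cis-fused BC enone: 3a-tert-butyl 1-methyl 2,6-dioxo-1,2,3,6,7,7a-hexahydro-3aH-indene-1,3a-dicarboxylate (C8 ester cis to H9) | O=C1C[C@H]2[C@H](C(=O)OC)C(=O)C[C@]2(C=C1)C(=O)OC(C)(C)C | intermediate
8 | lithium C5–C10 enolate of 7 | [Li+].O=C1C[C@H]2C(C(=O)OC)=C([O-])C[C@]2(C=C1)C(=O)OC(C)(C)C | intermediate
9 | C12 allylic alcohol of 7 (C13=C14) | O[C@H]1C[C@H]2[C@H](C(=O)OC)C(=O)C[C@]2(C=C1)C(=O)OC(C)(C)C | intermediate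
10 | N-(C12-allyl)-N-(2-nitrobenzenesulfonyl)hydrazine (C12 inverted) | NN([C@@H]1C[C@H]2[C@H](C(=O)OC)C(=O)C[C@]2(C=C1)C(=O)OC(C)(C)C)S(=O)(=O)c1ccccc1[N+](=O)[O-] | intermediate
11 | C12 allylic diazene | N=N[C@@H]1C[C@H]2[C@H](C(=O)OC)C(=O)C[C@]2(C=C1)C(=O)OC(C)(C)C | intermediate
12 | cis-fused BC β-keto ester: 3a-tert-butyl 1-methyl 2-oxo-1,2,3,4,7,7a-hexahydro-3aH-indene-1,3a-dicarboxylate (C12=C13) | C1=CC[C@H]2[C@H](C(=O)OC)C(=O)C[C@]2(C1)C(=O)OC(C)(C)C | intermediate
13 | dilithium C6,C10 dianion of 12 | [Li+].[Li+].C1=CC[C@H]2C(=C(OC)[O-])C([O-])=C[C@]2(C1)C(=O)OC(C)(C)C | intermediate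
14 | 6β-[(4-methoxybenzyloxy)methyl] derivative of 12 | C1=CC[C@H]2[C@H](C(=O)OC)C(=O)[C@H](COCc3ccc(OC)cc3)[C@]2(C1)C(=O)OC(C)(C)C | intermediate
15 | methyl 5-methoxy-3-oxopentanoate | COCCC(=O)CC(=O)OC | starting material
16 | methyl 3-oxopent-4-enoate | C=CC(=O)CC(=O)OC | intermediate
17 | C10 Michael adduct (C10 quaternary, CO2Me α, 5-methoxy-3,5-dioxopentyl β) | C1=CC[C@H]2[C@](C(=O)OC)(CCC(=O)CC(=O)OC)C(=O)[C@H](COCc3ccc(OC)cc3)[C@]2(C1)C(=O)OC(C)(C)C | intermediate
18 | ABC tricyclic enone (3-oxo, C4=C5, C19 CO2Me on C4) | C1=CC[C@H]3[C@]4(C(=O)OC)CCC(=O)C(C(=O)OC)=C4[C@H](COCc5ccc(OC)cc5)[C@]3(C1)C(=O)OC(C)(C)C | intermediate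
19 | lithium C3–C4 enolate (5β-H) | [Li+].C1=CC[C@H]3[C@]4(C(=O)OC)CCC([O-])=C(C(=O)OC)[C@H]4[C@H](COCc5ccc(OC)cc5)[C@]3(C1)C(=O)OC(C)(C)C | intermediate
20 | 3-oxo-4β-methyl-5β-H tricycle (C19 CO2Me α) | C1=CC[C@H]3[C@]4(C(=O)OC)CCC(=O)[C@@](C)(C(=O)OC)[C@H]4[C@H](COCc5ccc(OC)cc5)[C@]3(C1)C(=O)OC(C)(C)C | intermediate
21 | C3 tosylhydrazone of 20 | C1=CC[C@H]3[C@]4(C(=O)OC)CCC(=NNS(=O)(=O)c6ccc(C)cc6)[C@@](C)(C(=O)OC)[C@H]4[C@H](COCc5ccc(OC)cc5)[C@]3(C1)C(=O)OC(C)(C)C | intermediate
22 | 3-deoxy tricycle (C19, C20 methyl esters; C15 tert-butyl ester; C7 PMB ether) | C1=CC[C@H]3[C@]4(C(=O)OC)CCC[C@@](C)(C(=O)OC)[C@H]4[C@H](COCc5ccc(OC)cc5)[C@]3(C1)C(=O)OC(C)(C)C | intermediate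
23 | C7 alcohol | C1=CC[C@H]3[C@]4(C(=O)OC)CCC[C@@](C)(C(=O)OC)[C@H]4[C@H](CO)[C@]3(C1)C(=O)OC(C)(C)C | intermediate
24 | C7 acid | C1=CC[C@H]3[C@]4(C(=O)OC)CCC[C@@](C)(C(=O)OC)[C@H]4[C@H](C(=O)O)[C@]3(C1)C(=O)OC(C)(C)C | intermediate
25 | C7,C15 diacid | C1=CC[C@H]3[C@]4(C(=O)OC)CCC[C@@](C)(C(=O)OC)[C@H]4[C@H](C(=O)O)[C@]3(C1)C(=O)O | intermediate
26 | C7/C15 cyclic anhydride (6β) | C1=CC[C@H]3[C@]4(C(=O)OC)CCC[C@@](C)(C(=O)OC)[C@H]4[C@@H]5C(=O)OC(=O)[C@]35C1 | intermediate
27 | C15 acid, C7/C19/C20 trimethyl ester | C1=CC[C@H]3[C@]4(C(=O)OC)CCC[C@@](C)(C(=O)OC)[C@H]4[C@H](C(=O)OC)[C@]3(C1)C(=O)O | intermediate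
28 | C15 acid chloride | C1=CC[C@H]3[C@]4(C(=O)OC)CCC[C@@](C)(C(=O)OC)[C@H]4[C@H](C(=O)OC)[C@]3(C1)C(=O)Cl | intermediate
29 | C8 diazomethyl ketone, ABC triester with C12=C13 | C1=CC[C@H]3[C@]4(C(=O)OC)CCC[C@@](C)(C(=O)OC)[C@H]4[C@H](C(=O)OC)[C@]3(C1)C(=O)C=[N+]=[N-] | intermediate
30 | 12,16-cyclo 15-ketone trimethyl ester | [C@@H]15[C@@H]2[C@H]5C[C@H]3[C@]4(C(=O)OC)CCC[C@@](C)(C(=O)OC)[C@H]4[C@H](C(=O)OC)[C@]3(C2)C1=O | intermediate
31 | 17-nor 15-ketone trimethyl ester | C1[C@@H]2CC[C@H]3[C@]4(C(=O)OC)CCC[C@@](C)(C(=O)OC)[C@H]4[C@H](C(=O)OC)[C@]3(C2)C1=O | intermediate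
32 | 16-methylene 15-ketone trimethyl ester | C=C1[C@@H]2CC[C@H]3[C@]4(C(=O)OC)CCC[C@@](C)(C(=O)OC)[C@H]4[C@H](C(=O)OC)[C@]3(C2)C1=O | intermediate
33 | 7,19,20-trimethyl ester of the target gibberellin (15β-alcohol) | C=C1[C@@H]2CC[C@H]3[C@]4(C(=O)OC)CCC[C@@](C)(C(=O)OC)[C@H]4[C@H](C(=O)OC)[C@]3(C2)[C@@H]1O | intermediate
34 | target gibberellin, member 66 of the gibberellin A series: 15β-hydroxy-C20-gibberell-16-ene-7,19,20-trioic acid | C=C1[C@@H]2CC[C@H]3[C@]4(C(=O)O)CCC[C@@](C)(C(=O)O)[C@H]4[C@H](C(=O)O)[C@]3(C2)[C@@H]1O | target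

**Count and risks**

Total: 21 steps. Longest linear sequence: 21 steps (from 1).

Steps most likely to fail:

Step 8. The vinyl ketone may add to the concave face of the C10 enolate (the β C8 ester sits 1,3 to C10), or it may polymerise before capture. C10 could then form with poor diastereoselectivity or conversion. Fallback, from 14 back to 17: a Michael addition to acrolein under the appropriate pseudo-enantiomer of a 6′-hydroxy cinchona base, where the catalyst rather than the substrate should choose the C10 face, would give the C10 3-oxopropyl aldehyde F1. Methyl diazoacetate with SnCl2 (0.1 equiv) in CH2Cl2 then inserts its carbon into the aldehyde C–H bond (Roskamp homologation). This delivers β-keto ester 17 without any free vinyl ketone, and the ketone and esters are left alone.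

Step 10. LiBH(s-Bu)3 may attack the C3 carbonyl (1,2-reduction) or fail to reach the fully substituted C5, and methylation of the enolate in the presence of the borane may stall. Fallback, from 18 back to 20: conjugate reduction with the copper hydride hexamer [(Ph3P)CuH]6 in wet PhMe (hydrocupration, then protonation) gives the isolated 5β-H β-keto ester F2. F2 is then methylated in a separate operation with MeI and K2CO3 in acetone to 20.

Step 5. Incomplete masking of the β-keto ester may let the hydride reduce the C5 ketone, or the free β-keto ester may interfere in the Mitsunobu step that follows. Fallback, from 7 back to 12: Me3SiCHN2 in MeOH/PhMe O-methylates the β-keto ester to the methyl enol ether F3. TsNHNH2 then condenses with the only remaining ketone (C12) to give the tosylhydrazone F4. Catecholborane followed by NaOAc·3H2O reduces it with allylic transposition to the C12=C13 enol ether F5, and aqueous HCl hydrolyses this to 12.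

**Further compounds**

F1 | step 8 | C10 3-oxopropyl (aldehyde) Michael adduct of 14 | C1=CC[C@H]2[C@](C(=O)OC)(CCC=O)C(=O)[C@H](COCc3ccc(OC)cc3)[C@]2(C1)C(=O)OC(C)(C)C
F2 | step 10 | 5β-H β-keto ester (C4 epimerisable, ester drawn equatorial) | C1=CC[C@H]3[C@]4(C(=O)OC)CCC(=O)[C@H](C(=O)OC)[C@H]4[C@H](COCc5ccc(OC)cc5)[C@]3(C1)C(=O)OC(C)(C)C
F3 | step 5 | methyl enol ether of 7 (C5 OMe, C5=C10) | O=C1C[C@H]2C(C(=O)OC)=C(OC)C[C@]2(C=C1)C(=O)OC(C)(C)C
F4 | step 5 | C12 tosylhydrazone of the methyl enol ether | Cc1ccc(cc1)S(=O)(=O)NN=C1C[C@H]2C(C(=O)OC)=C(OC)C[C@]2(C=C1)C(=O)OC(C)(C)C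
F5 | step 5 | C12=C13 methyl enol ether | C1=CC[C@H]2C(C(=O)OC)=C(OC)C[C@]2(C1)C(=O)OC(C)(C)C
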